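**Plan**

- Ring B (the pyranone) is a β-aryloxy ketone: O1 is bonded to C2, C2 is β to the C4 carbonyl, and O1 and the acyl carbon sit ortho on the bromohydroquinone ring A. This is the retron of an intramolecular oxa-Michael addition, which is also the last event of the presumed biosynthesis (open-chain aryl enone → chromanone).
- Cuts: first O1–C2 (ring B opens to an (E)-o-hydroxyaryl enone), then C4–C4a (aryllithium plus a C10 enal, with oxidation), then the tertiary C–OH back to the 6,7-alkene of geranyl acetate.
- Forward: the hydrated C10 enal is made from geranyl acetate, the ring A block from 2,5-dibromohydroquinone; they are joined, oxidised to the enone, the phenols are unmasked, and ring B is closed last, in the final step.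
- Stereochemistry: the single stereocentre C2 (R) is created in the ring closure by a bifunctional cinchona squaramide acting on the E-enone; the E geometry is inherited from geraniol.

Key step: step 7

Assumption: no close precedent fixes the sense of induction in step 7, so the quinidine-derived catalyst is written and its quinine-derived pseudoenantiomer is to be used instead if the Si face turns out to be favoured; the configuration of the product is to be checked by anomalous-dispersion X-ray analysis (bromine).

**Route**

Step 1
Reactants: 1 geranyl acetate, (2E)-3,7-dimethylocta-2,6-dien-1-yl acetate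
Product: 4 (2E)-3,7-dimethyloct-2-ene-1,7-diol, via organomercurial 2 (not isolated), via hydroxy acetate 3 (not isolated)
Conditions: Hg(OAc)2 (1.05 equiv), THF/H2O 1:1, rt; then 3 M aq NaOH, NaBH4, 0 °C; then MeOH, rt
Reagents that add atoms: water, O
Why: Markovnikov oxymercuration–demercuration hydrates the electron-rich, remote 6,7-alkene well ahead of the 2,3-alkene that the allylic acetate deactivates, and the alkaline demercuration medium with added MeOH saponifies the acetate in the same pot, so that no stereocentre is left.

Step 2
Reactants: 4 (2E)-3,7-dimethyloct-2-ene-1,7-diol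
Product: 5 (2E)-7-hydroxy-3,7-dimethyloct-2-enal
Conditions: activated MnO2 (15 equiv), CH2Cl2, rt
Reagents that add atoms: none
Why: Allylic oxidation with MnO2 takes the primary allylic alcohol to the enal without touching the tertiary alcohol or the E geometry, as in the oxidation of geraniol to geranial.

Step 3
Reactants: 6 2,5-dibromobenzene-1,4-diol (2,5-dibromohydroquinone)
Product: 7 1,4-dibromo-2,5-bis(1-ethoxyethoxy)benzene (mixture of diastereomers at the acetal carbons)
Conditions: ethyl vinyl ether (4 equiv), PPTS (5 mol %), CH2Cl2, 0 °C → rt
Reagents that add atoms: ethyl vinyl ether, C=COCC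
Why: Acid-catalysed addition of both phenols to the enol ether gives 1-ethoxyethyl acetals that tolerate organolithium reagents, assist the later bromine–lithium exchange by chelation and leave under very weak acid; the acetal centres are uncontrolled and are removed in step 6.

Step 4
Reactants: 7 1,4-dibromo-2,5-bis(1-ethoxyethoxy)benzene; 5 (2E)-7-hydroxy-3,7-dimethyloct-2-enal
Product: 9 (2E)-1-[4-bromo-2,5-bis(1-ethoxyethoxy)phenyl]-3,7-dimethyloct-2-ene-1,7-diol, via aryllithium 8 (not isolated)
Conditions: 7 (2.2 equiv), n-BuLi (2.2 equiv), THF, −78 °C; then 5 (1.0 equiv), −78 → −40 °C; then H2O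
Reagents that add atoms: none
Why: Bromine–lithium exchange at −78 °C with one equivalent of n-BuLi per arene should stop at the monolithio stage, and the aryllithium adds 1,2 to the β,β-disubstituted enal after one equivalent has been spent on the tertiary O–H, which forms the C4–C4a bond of the target para to the remaining bromine; the carbinol centre is uncontrolled and is destroyed in step 5.

Step 5
Reactants: 9 (2E)-1-[4-bromo-2,5-bis(1-ethoxyethoxy)phenyl]-3,7-dimethyloct-2-ene-1,7-diol
Product: 10 (2E)-1-[4-bromo-2,5-bis(1-ethoxyethoxy)phenyl]-7-hydroxy-3,7-dimethyloct-2-en-1-one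
Conditions: activated MnO2 (20 equiv), CH2Cl2, rt
Reagents that add atoms: none
Why: MnO2 oxidises the doubly activated (benzylic and allylic) carbinol to the aryl enone under neutral conditions that spare the acetals, the tertiary alcohol, the aryl bromide and the E geometry.

Step 6
Reactants: 10 (2E)-1-[4-bromo-2,5-bis(1-ethoxyethoxy)phenyl]-7-hydroxy-3,7-dimethyloct-2-en-1-one
Product: 11 (2E)-1-(4-bromo-2,5-dihydroxyphenyl)-7-hydroxy-3,7-dimethyloct-2-en-1-one
Conditions: PPTS (0.2 equiv), MeOH, rt, dark
Reagents that add atoms: none
Why: Transacetalisation to methanol under pyridinium tosylate catalysis frees both phenols with an acid too weak to protonate the enone or ionise the tertiary alcohol, and the freed C2′ hydroxyl is held in a hydrogen bond to the ketone, so that ring closure should not start without a base.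

Step 7
Reactants: 11 (2E)-1-(4-bromo-2,5-dihydroxyphenyl)-7-hydroxy-3,7-dimethyloct-2-en-1-one
Product: 12 (2R)-7-bromo-6-hydroxy-2-(4-hydroxy-4-methylpentyl)-2-methyl-2,3-dihydro-4H-chromen-4-one
Conditions: squaramide from 9-amino-9-deoxy-epi-quinidine and 3,5-bis(trifluoromethyl)aniline (10 mol %), toluene/CH2Cl2 4:1, −20 °C, argon, dark
Reagents that add atoms: none
Why: Proposed new method: the quinuclidine nitrogen of the catalyst takes up the proton of the C2′ phenol while the two squaramide N–H bonds hold the enone carbonyl, the phenoxide oxygen adds to C3 of the enone, and the resulting enol(ate) is protonated at C2 to give the ketone. The closest known reaction types are the bifunctional cinchona thiourea- or squaramide-catalysed intramolecular oxa-Michael cyclisations of o-hydroxyaryl enones to flavanones and 2-monosubstituted chromanones, and the racemic amine-mediated closure of β,β-dialkyl enones in the Kabbe chromanone synthesis; what is new is the enantioselective creation of a fully substituted C–O centre from a β-methyl-β-alkyl enone. Ring B closes in the 6-endo-trig mode through the O1–C2 bond. The only stereocentre, C2, is set by the catalyst, which must deliver the oxygen to the Re face of C3 of the enone (priorities C2 > C4 > CH3) to give (R); this presupposes the geometrically pure E-enone secured by geranyl acetate and by working in the dark. The step needs enantioface selectivity over the uncatalysed background, which the internal O–H···O=C hydrogen bond, the low temperature and the non-polar medium should hold down. Chemoselectivity is secured because the C5′ phenol cannot reach C3 and the tertiary alcohol is far less acidic than the phenol, and the low temperature with a neutral work-up should keep the retro-oxa-Michael racemisation channel closed.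

**Compound list**

1 | geranyl acetate, (2E)-3,7-dimethylocta-2,6-dien-1-yl acetate | CC(=O)OC/C=C(\C)CCC=C(C)C | starting material
2 | (2E)-6-(acetoxymercurio)-7-hydroxy-3,7-dimethyloct-2-en-1-yl acetate (racemic at C6) | CC(=O)OC/C=C(\C)CCC([Hg]OC(C)=O)C(C)(C)O | intermediate
3 | (2E)-7-hydroxy-3,7-dimethyloct-2-en-1-yl acetate | CC(=O)OC/C=C(\C)CCCC(C)(C)O | intermediate
4 | (2E)-3,7-dimethyloct-2-ene-1,7-diol | OC/C=C(\C)CCCC(C)(C)O | intermediate
5 | (2E)-7-hydroxy-3,7-dimethyloct-2-enal | O=C/C=C(\C)CCCC(C)(C)O | intermediate
6 | 2,5-dibromobenzene-1,4-diol | Oc1cc(Br)c(O)cc1Br | starting material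
7 | 1,4-dibromo-2,5-bis(1-ethoxyethoxy)benzene (diastereomer mixture) | CCOC(C)Oc1cc(Br)c(OC(C)OCC)cc1Br | intermediate
8 | [4-bromo-2,5-bis(1-ethoxyethoxy)phenyl]lithium | [Li]c1cc(OC(C)OCC)c(Br)cc1OC(C)OCC | intermediate
9 | (2E)-1-[4-bromo-2,5-bis(1-ethoxyethoxy)phenyl]-3,7-dimethyloct-2-ene-1,7-diol (carbinol and acetal centres uncontrolled) | CCOC(C)Oc1cc(Br)c(OC(C)OCC)cc1C(O)/C=C(\C)CCCC(C)(C)O | intermediate
10 | (2E)-1-[4-bromo-2,5-bis(1-ethoxyethoxy)phenyl]-7-hydroxy-3,7-dimethyloct-2-en-1-one | CCOC(C)Oc1cc(Br)c(OC(C)OCC)cc1C(=O)/C=C(\C)CCCC(C)(C)O | intermediate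
11 | (2E)-1-(4-bromo-2,5-dihydroxyphenyl)-7-hydroxy-3,7-dimethyloct-2-en-1-one | Oc1cc(Br)c(O)cc1C(=O)/C=C(\C)CCCC(C)(C)O | intermediate
12 | (2R)-7-bromo-6-hydroxy-2-(4-hydroxy-4-methylpentyl)-2-methyl-2,3-dihydro-4H-chromen-4-one | CC(C)(O)CCC[C@]1(C)CC(=O)c2cc(O)c(Br)cc2O1 | target

**Count and risks**

Total steps: 7. Longest linear sequence: 6 (steps 1, 2, 4, 5, 6, 7, from geranyl acetate).

Steps most likely to fail:

1. Step 7. The catalyst may discriminate poorly, or in the wrong sense, between the two faces of a β-methyl-β-alkyl enone. Uncatalysed closure or E/Z isomerisation may erode the selectivity, and the more acidic C5′ phenol may tie up the basic site of the catalyst. Fallback (known chemistry), setting out from 11: ring closure with an achiral amine (Et3N or pyrrolidine, EtOH, rt, the oxa-Michael half of the Kabbe chromanone synthesis) gives racemic 7-bromo-6-hydroxy-2-(4-hydroxy-4-methylpentyl)-2-methylchroman-4-one F1. Preparative chromatography on a chiral stationary phase (amylose tris(3,5-dimethylphenylcarbamate), CO2/MeOH) separates the (2R)-enantiomer from the (2S)-enantiomer F2, which is set aside. The fallback rejoins the route at 12.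

2. Step 4. The exchange may run on to the dilithio arene, the aryllithium may act as a base toward the γ-hydrogens of the enal instead of adding, and the ionisable benzylic and allylic carbinol may decompose on isolation. Fallback, setting out from 5: Pinnick oxidation (NaClO2, NaH2PO4, 2-methyl-2-butene, t-BuOH/H2O) gives (2E)-7-hydroxy-3,7-dimethyloct-2-enoic acid F3. Coupling with N,O-dimethylhydroxylamine hydrochloride (EDC·HCl, HOBt, i-Pr2NEt, CH2Cl2) gives the Weinreb amide (2E)-7-hydroxy-N-methoxy-N,3,7-trimethyloct-2-enamide F4. Addition of aryllithium 8 (2.2 equiv, THF, −78 °C) and aqueous work-up gives the ketone directly. The fallback rejoins the route at 10, so that carbinol 9 and step 5 are not needed.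

3. Step 1. Hydration may not be fully site-selective between the two trisubstituted alkenes, and organomercury residues may be carried into the diol. Fallback, setting out from 1: mCPBA (1.0 equiv, CH2Cl2, 0 °C) epoxidises the more electron-rich 6,7-alkene to 6,7-epoxygeranyl acetate F5. LiAlH4 (THF, 0 °C → rt) then delivers hydride to the less substituted epoxide carbon, which leaves the tertiary alcohol, and cleaves the acetate. The fallback rejoins the route at 4.

**Further compounds**

F1 | step 7 | racemic 7-bromo-6-hydroxy-2-(4-hydroxy-4-methylpentyl)-2-methylchroman-4-one | CC(C)(O)CCCC1(C)CC(=O)c2cc(O)c(Br)cc2O1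
F2 | step 7 | (2S)-7-bromo-6-hydroxy-2-(4-hydroxy-4-methylpentyl)-2-methyl-2,3-dihydro-4H-chromen-4-one | CC(C)(O)CCC[C@@]1(C)CC(=O)c2cc(O)c(Br)cc2O1
F3 | step 4 | (2E)-7-hydroxy-3,7-dimethyloct-2-enoic acid | OC(=O)/C=C(\C)CCCC(C)(C)O
F4 | step 4 | (2E)-7-hydroxy-N-methoxy-N,3,7-trimethyloct-2-enamide | CON(C)C(=O)/C=C(\C)CCCC(C)(C)O
F5 | step 1 | 6,7-epoxygeranyl acetate, (2E)-5-(3,3-dimethyloxiran-2-yl)-3-methylpent-2-en-1-yl acetate (racemic) | CC(=O)OC/C=C(\C)CCC1OC1(C)C
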